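## Retrosynthetic overview

1. Ring numbering used throughout: C1 (CHOAc), C2 (=CH), C3 (=C–C7H2OBz), C4 (CHOH), C5 (CHOBz), C6 (CHOH). The plan rests on one feature: the C5/C6 cis-diol lies meta and para to C3, the ring carbon bearing C7, and these are the two carbons left as a free alkene when a C7-substituted benzene is bridged across C1 and C4.
2. C5–OBz ⇐ regioselective opening of a C5/C6 cyclic orthobenzoate; cis C1–OAc/C4–OH ⇐ 1,4-addition of AcOH under Pd(PPh3)4 to a C3–C4 vinyl epoxide lying anti to the C5/C6 oxygens.
3. Epoxide ⇐ diene C1=C2–C3=C4 with a free C7 hydroxyl ⇐ loss of N2 from a urazole-bridged bicycle. The C7 benzoate cannot survive the alkaline urazole cleavage, so the freed hydroxyl is used to direct the epoxidation and is benzoylated afterwards.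
4. Bicycle ⇐ benzyl benzoate + 4-methyl-1,2,4-triazoline-3,5-dione (MTAD) by visible-light para-cycloaddition across C1/C4, with OsO4 on C5=C6 in the same pot; the racemic diol is resolved with a lipase.
5. Ring order: the carbocycle is the benzyl ring of the starting ester; the only ring made is the temporary 2,3-diazabicyclo[2.2.2]octene (step 1), removed in step 4. The acetonide and orthoester rings are protecting devices.

Key step: step 1

Assumption: in step 2 the lipase is taken to acylate the (1S,4R,5S,6R)-enantiomer of 4 faster, so the needed (1R,4S,5R,6S)-diol 5 is the unreacted alcohol; the sense would be checked on a derivative before material is committed.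

Convention: "lower face" is the ring face carrying the C5 and C6 oxygens; "upper face" is the opposite one. Descriptors given with locants 1–6 refer to the ring numbering above.

## Route

Step 1
Reactants: 1 benzyl benzoate; 2 4-methyl-1,2,4-triazoline-3,5-dione (MTAD)
Product: 4 racemic urazole-bridged bicyclo[2.2.2]octene cis-5,6-diol (N–N bridge across C1/C4 on the upper face; C2=C3 bearing C7H2OBz; both hydroxyls on the lower face), via arene–MTAD cycloadduct 3 (not isolated)
Conditions: 1 (2 equiv), 2 (1 equiv), CH2Cl2, white LEDs, −78 °C; then OsO4 (5 mol %), NMO (1.3 equiv), acetone/H2O, −78 → 0 °C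
Reagents that add atoms: osmium tetroxide O=[Os](=O)(=O)=O; N-methylmorpholine N-oxide C[N+]1([O-])CCOCC1; water O
Why: Visible light excites 2 (n→π*), and the excited triazolinedione adds across the para-related C1 and C4 of the electron-richer benzyl ring of 1 in a dearomative [4+2] photocycloaddition; the closest known reaction type is the arenophile cycloaddition of monosubstituted benzenes with in situ osmylation. The only ring formed, the 2,3-diazabicyclo[2.2.2]octadiene of 3, closes intermolecularly by two C–N bonds made suprafacially on one arene face, which fixes C1 and C4 relative to each other; the two arene faces are enantiotopic, so the adduct is racemic. Because 3 reverts to arene and 2 on warming, OsO4 is added cold and takes the strained, unsubstituted C5=C6 alkene by [3+2] cycloaddition to an osmate ester that NMO and water turn over. Both C–O bonds at C5 and C6 form syn from the alkene face turned away from the urazole carbonyls, so the diol is cis and anti to the N–N bridge. Three selectivities are needed: ring selectivity, secured because the benzoyl ring is deactivated by its ester carbonyl toward the electrophilic excited 2; 2,5-regiochemistry, secured because C–N bond formation avoids the substituted C3; and alkene selectivity, secured because C2=C3 is trisubstituted and carries the electron-withdrawing C7H2OBz group.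

Step 2
Reactants: 4 racemic bicyclic cis-diol
Product: 5 (1R,4S,5R,6S)-bicyclic cis-diol (single enantiomer of 4)
Conditions: Amano lipase PS (Burkholderia cepacia, immobilised), vinyl acetate (3 equiv), THF/MTBE, 35 °C, run slightly past half conversion; chromatography
Reagents that add atoms: none
Why: Lipase-catalysed acylative kinetic resolution of a cyclic secondary diol with an irreversible acyl donor should acetylate one enantiomer (expected at the less hindered C6 hydroxyl) and leave the other untouched; no stereocenter is formed or changed, and running past half conversion protects the enantiomeric purity of the recovered diol.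

Step 3
Reactants: 5 (1R,4S,5R,6S)-bicyclic cis-diol
Product: 6 C5/C6 acetonide of 5
Conditions: 2,2-dimethoxypropane, p-TsOH·H2O (cat.), acetone, rt
Reagents that add atoms: 2,2-dimethoxypropane COC(C)(C)OC
Why: Acid-catalysed transketalisation closes a dioxolane readily on the eclipsed cis-diol of the bicyclo[2.2.2] frame; the benzoate and urazole are inert and no stereocenter is touched.

Step 4
Reactants: 6 C5/C6 acetonide of 5
Product: 9 [(3aR,7aS)-2,2-dimethyl-3a,7a-dihydro-1,3-benzodioxol-5-yl]methanol (diene C1=C2–C3=C4 with free C7–OH), via bicyclic hydrazine 7 (not isolated), via bicyclic diazene 8 (not isolated)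
Conditions: KOH, i-PrOH, 85 °C, degassed; AcOH to pH 5–6, 0 °C; CuCl2 (2.2 equiv), H2O, 0 °C → rt; NH4OH work-up
Reagents that add atoms: none
Why: Alkaline urazole hydrolysis with decarboxylation gives the cyclic hydrazine (the C7 benzoate is saponified in the same operation), CuCl2 oxidises it to the 2,3-diazabicyclo[2.2.2]octa-2,5-diene, and this loses N2 by retro-[4+2] cycloreversion at or below room temperature; C5 and C6 are not involved and the acetonide guards the dihydrodiol against aromatisation.

Step 5
Reactants: 9 dienyl alcohol
Product: 10 C3–C4 epoxy alcohol (epoxide oxygen on the upper face, anti to the acetonide; C1=C2 retained)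
Conditions: VO(acac)2 (3 mol %), t-BuOOH (1.3 equiv, decane), CH2Cl2, 0 °C
Reagents that add atoms: tert-butyl hydroperoxide CC(C)(C)OO
Why: In this hydroxyl-directed vanadium-catalysed epoxidation the C7 alkoxide binds the metal peroxide and delivers oxygen only to the allylic C3=C4 alkene, not to the homoallylic C1=C2; oxygen enters on the face opposite the dioxolane at C5, which sets C3 and C4.

Step 6
Reactants: 10 epoxy alcohol
Product: 11 C7 benzoate of 10
Conditions: BzCl, Et3N, DMAP (cat.), CH2Cl2, 0 °C
Reagents that add atoms: benzoyl chloride O=C(Cl)c1ccccc1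
Why: DMAP-catalysed acylation of the unhindered primary alcohol restores the C7 benzoate in a cold basic medium that should leave the vinyl epoxide and acetonide intact.

Step 7
Reactants: 11 vinyl epoxide benzoate; 12 acetic acid
Product: 13 C1 acetate / C4 alcohol (both on the upper face, cis to each other), C2=C3 alkene, C5/C6 acetonide, C7 benzoate
Conditions: Pd(PPh3)4 (2 mol %), 12 (1.2 equiv), THF, 0 °C, short reaction time
Reagents that add atoms: none
Why: In this Tsuji–Trost-type opening zerovalent palladium ionises the allylic C3–O bond with inversion, AcOH protonates the C4 alkoxide, and acetate attacks the less substituted allyl terminus C1 anti to palladium; the double inversion places the C1 acetate cis to the C4 hydroxyl, whose own C–O bond is never broken.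

Step 8
Reactants: 13 acetate alcohol acetonide
Product: 14 C4,C5,C6-triol (C1–OAc and C7–OBz retained)
Conditions: TFA/H2O (9:1), CH2Cl2, 0 °C
Reagents that add atoms: none
Why: Acid hydrolysis of the isopropylidene acetal in cold aqueous acid frees the cis-diol, while the two esters and the allylic alcohol, deactivated toward ionisation by their oxygen neighbours, should persist.

Step 9
Reactants: 14 triol
Product: 16 [(3R,4S,5R,6S)-3-acetoxy-5-(benzoyloxy)-4,6-dihydroxycyclohex-1-en-1-yl]methyl benzoate (target; (1R,4S,5R,6S) in the ring numbering used here), via cyclic orthobenzoate 15 (not isolated)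
Conditions: PhC(OMe)3 (1.2 equiv), CSA (cat.), MeCN, rt; then 80 % aq. AcOH, rt
Reagents that add atoms: trimethyl orthobenzoate COC(OC)(OC)c1ccccc1; water O
Why: Orthoester exchange engages only the cis C5/C6 diol, and acid hydrolysis through the 1,3-dioxolan-2-ylium ion is known to leave the ester on the axial oxygen; the half-chair that relieves allylic 1,2-strain by placing the C4 hydroxyl pseudoaxial next to the substituted C3 makes C5–O axial, so the benzoate should end on C5.

## Compound list

1 | benzyl benzoate | O=C(OCc1ccccc1)c1ccccc1 | starting material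
2 | 4-methyl-1,2,4-triazoline-3,5-dione (MTAD) | CN1C(=O)N=NC1=O | starting material
3 | racemic arene–MTAD 2,5-cycloadduct (drawn as the enantiomer carried forward) | CN1C(=O)N2[C@@H]3C=C(COC(=O)c4ccccc4)[C@H](N2C1=O)C=C3 | intermediate (not isolated)
4 | racemic urazole-bridged bicyclic cis-5,6-diol (drawn as the enantiomer carried forward) | CN1C(=O)N2[C@@H]3C=C(COC(=O)c4ccccc4)[C@H](N2C1=O)[C@@H](O)[C@H]3O | intermediate
5 | (1R,4S,5R,6S)-bicyclic cis-diol, single enantiomer | CN1C(=O)N2[C@@H]3C=C(COC(=O)c4ccccc4)[C@H](N2C1=O)[C@@H](O)[C@H]3O | intermediate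
6 | C5/C6 acetonide of 5 | CN1C(=O)N2[C@@H]3C=C(COC(=O)c4ccccc4)[C@H](N2C1=O)[C@H]4OC(C)(C)O[C@@H]34 | intermediate
7 | bicyclic hydrazine (NH–NH bridge, C7–OH, acetonide) | OCC1=C[C@H]2NN[C@@H]1[C@H]3OC(C)(C)O[C@@H]23 | intermediate (not isolated)
8 | bicyclic diazene (N=N bridge) | OCC1=C[C@H]2N=N[C@@H]1[C@H]3OC(C)(C)O[C@@H]23 | intermediate (not isolated)
9 | [(3aR,7aS)-2,2-dimethyl-3a,7a-dihydro-1,3-benzodioxol-5-yl]methanol | OCC1=C[C@H]2OC(C)(C)O[C@H]2C=C1 | intermediate
10 | C3–C4 epoxy alcohol, epoxide anti to the acetonide | OC[C@@]12O[C@@H]1[C@H]3OC(C)(C)O[C@H]3C=C2 | intermediate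
11 | C7 benzoate of 10 | O=C(OC[C@@]12O[C@@H]1[C@H]3OC(C)(C)O[C@H]3C=C2)c1ccccc1 | intermediate
12 | acetic acid | CC(=O)O | starting material
13 | C1 acetate, C4 alcohol, C5/C6 acetonide, C7 benzoate | CC(=O)O[C@@H]1C=C(COC(=O)c2ccccc2)[C@H](O)[C@H]2OC(C)(C)O[C@@H]12 | intermediate
14 | C4,C5,C6-triol with C1 acetate and C7 benzoate | CC(=O)O[C@@H]1C=C(COC(=O)c2ccccc2)[C@H](O)[C@@H](O)[C@H]1O | intermediate
15 | C5/C6 cyclic methyl orthobenzoate of 14 (orthoester carbon unassigned) | CC(=O)O[C@@H]1C=C(COC(=O)c2ccccc2)[C@H](O)[C@H]2OC(OC)(c3ccccc3)O[C@@H]12 | intermediate (not isolated)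
16 | [(3R,4S,5R,6S)-3-acetoxy-5-(benzoyloxy)-4,6-dihydroxycyclohex-1-en-1-yl]methyl benzoate | CC(=O)O[C@@H]1C=C(COC(=O)c2ccccc2)[C@H](O)[C@@H](OC(=O)c2ccccc2)[C@H]1O | target

## Totals and risks

Total step count: 9. Longest linear sequence: 9 steps (1 + 2 → 16; acetic acid 12 enters at step 7).

Steps most likely to fail:

Step 2. The enzyme may discriminate the two enantiomers of the hindered bicyclic diol poorly, or may acylate the needed one, so that 5 would be recovered with insufficient enantiomeric purity. The fallback replaces the enzyme by a classical resolution through covalent diastereomers and sets out from racemic 4. Both hydroxyls are acylated with (1S)-(−)-camphanic chloride (pyridine, DMAP, CH2Cl2), and the two diastereomeric diesters are separated by crystallisation or chromatography to give the bis-camphanate of the (1R,4S,5R,6S)-diol F1. K2CO3 in MeOH then removes both camphanates and the C7 benzoate to give the bicyclic urazole triol F2. 2,2-Dimethoxypropane with p-TsOH in acetone closes the C5/C6 acetonide to give the acetonide alcohol F3. F3 is submitted to the conditions of step 4 and comes back to the route at 9.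

Step 9. Both half-chairs of the orthoester may be populated, so that water could open the dioxolanylium ion toward either oxygen, and the benzoate could also migrate between C5, C6 and C4. The fallback uses tin-templated acylation, which selects the equatorial rather than the axial oxygen of a cis-diol and so serves the case in which the orthoester opens toward C6. It sets out from 14: Me2SnCl2 (cat.), BzCl (1.1 equiv) and K2CO3 in THF at rt should pass through the C5/C6 dimethylstannylene acetal F4 and deliver the monobenzoate directly, coming back to the route at 16.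

Step 7. Palladium may also ionise the primary allylic benzoate at C7 or the newly formed allylic acetate, scrambling the esters, or acetate may attack C3 instead of C1. The fallback avoids the epoxide and palladium and sets out from 9. Benzoylation (BzCl, Et3N, DMAP) gives the dienyl benzoate F5. Singlet oxygen (O2, tetraphenylporphyrin, visible light, CH2Cl2, −30 °C) adds across C1 and C4 anti to the acetonide to give the endoperoxide F6. Zn in AcOH/CH2Cl2 cleaves the O–O bond to give the cis-1,4-diol F7. Ac2O (1.05 equiv) with 2,4,6-collidine at −20 °C should acetylate the less hindered C1 hydroxyl, since the C4 hydroxyl is flanked by the substituted C3, and comes back to the route at 13.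

## Further compounds

F1 | step 2 | bis-(1S)-camphanate of the (1R,4S,5R,6S)-diol | CN1C(=O)N2[C@@H]3C=C(COC(=O)c4ccccc4)[C@H](N2C1=O)[C@@H](OC(=O)[C@@]45CC[C@@](C)(C(=O)O4)C5(C)C)[C@H]3OC(=O)[C@@]45CC[C@@](C)(C(=O)O4)C5(C)C
F2 | step 2 | bicyclic urazole triol (C5–OH, C6–OH, C7–OH) | CN1C(=O)N2[C@@H]3C=C(CO)[C@H](N2C1=O)[C@@H](O)[C@H]3O
F3 | step 2 | C5/C6 acetonide of F2 with free C7–OH | CN1C(=O)N2[C@@H]3C=C(CO)[C@H](N2C1=O)[C@H]4OC(C)(C)O[C@@H]34
F4 | step 9 | C5/C6 dimethylstannylene acetal of 14 | CC(=O)O[C@@H]1C=C(COC(=O)c2ccccc2)[C@H](O)[C@H]2O[Sn](C)(C)O[C@@H]12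
F5 | step 7 | C7 benzoate of dienol 9 | O=C(OCC1=C[C@H]2OC(C)(C)O[C@H]2C=C1)c1ccccc1
F6 | step 7 | C1/C4 endoperoxide anti to the acetonide | O=C(OCC1=C[C@H]2OO[C@@H]1[C@H]3OC(C)(C)O[C@@H]23)c1ccccc1
F7 | step 7 | cis-C1,C4-diol with C5/C6 acetonide and C7 benzoate | O[C@@H]1C=C(COC(=O)c2ccccc2)[C@H](O)[C@H]2OC(C)(C)O[C@@H]12
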